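Ask where the flask ends. From first row to last of the grey, teal and red runs the isomer of the product A climbs while the target sinks, so I expect the end to belong to the isomer; what remains is how fast the ratio r, target over isomer, falls with time t.

| setting | grey | teal | red | flask |
|---|---|---|---|---|
| substrate | 0.034 M | 0.075 M | 0.050 M | 0.050 M |
| reagent | 0.075 M | 0.075 M | 0.037 M | 0.0750 M |
| remark | run made earlier | run made earlier | run made earlier |  |
| time |  |  |  | 25 min |

- grey (time / min: target / %, isomer of the product A / %): 3.00: 14.5, 30.9; 6.00: 9.1, 46.3; 10.0: 9.6, 58.4; 12.0: 8.3, 61.7; 15.0: 6.5, 64.0; 20.0: 6.1, 72.4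
- teal (time / min: target / %, isomer of the product A / %): 1.33: 14.1, 15.0; 4.00: 11.3, 31.6; 8.00: 7.5, 45.4; 10.0: 6.7, 51.2; 15.0: 5.6, 59.6; 20.0: 4.8, 65.7
- red (time / min: target / %, isomer of the product A / %): 4.00: 6.9, 22.4; 8.00: 5.7, 34.6; 12.0: 4.2, 42.8; 15.0: 3.8, 46.0; 20.0: 4.0, 50.9

(scatter of a reading: 1 percentage point)

* ratio of target to isomer of the product A at 20 s
* ratio of target to isomer of the product A at 3.0 min
* ratio of target to isomer of the product A at 25 min



Multiply r by t. Read it in the first row of each run, where the target is large: grey gives 1.41 min, teal 1.25 min, red 1.23 min. The new flask takes its substrate charge from red and its reagent charge from grey, so carry the mean as the balance time T, the time at which r·t puts target and isomer level: 1.30 min. The last rows give 1.57 min, more than T, but there a scatter of 1 percentage point sits on a smaller target, in the teal run 4.8% against 14.1% in its first row, so hold to T.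

Now climb the ladder. Near T the two stand level: teal shows r = 0.940 at 1.33 min. At 3.0 min the isomer leads, and my r is 0.433. At 25 min my r is 0.0520. Below the rung T stands 20 s, earlier than any reading: T gives 3.90 there, which I hold loosely.

The forecast, holding that “the ratio depends almost only on time, not on substrate or reagent level”, says 3.5, below my figure, then 0.46 and 0.065, each above mine.

The flask gives 1.63, 0.410 and 0.0536.

    substrate + reagent → intermediate + by-product (k = 0.170 L mol⁻¹ s⁻¹)
    intermediate ⇌ target (K = 1.70, k = 0.0220 s⁻¹)
    intermediate ⇌ isomer of the product A (K = 200, k = 0.0110 s⁻¹)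
    target ⇌ isomer of the product B (K = 3.80, k = 0.0170 s⁻¹)

In this flask r·t comes to 1.23 min at 3.0 min and 1.34 min at 25 min, both near T, but to 0.543 min at 20 s, well below it. Take the neighbouring flask with 0.019 M of reagent, substrate and time unchanged: T reckons 0.0520 at 25 min, and that neighbour gives 0.0544, level with the recipe flask. The reagent there is the limiting reagent: that neighbour ends with 0.0229% of its reagent and 62.0% of its substrate.

(The numbers in the tables are calculated for substances that don't exist, noise included.)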